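## Retrosynthetic overview
1. The CH2OH group comes from a last-step 1,2-reduction of the corresponding bicyclic 2-alkyl-dienal.
2. Both carbocycles are opened at once (C4–C5 and C9–C10) to an acyclic C25 polyene aldehyde that already carries the butenolide. The forward reaction is one proton-initiated cationic cascade ending in loss of H-9.
3. The (Z)-C5=C10 olefin encodes the cis ring fusion by anti addition. A confined chiral Brønsted acid sets the absolute sense. The electron-poor trienal/butenolide tail stops the cascade after two rings.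
4. The acyclic chain is cut at C13=C14 (crossed aldol condensation) and at C8=C9 (Wittig on nerylacetone). The C8=C9 geometry does not matter, because C9 ends up sp2.
5. Ring order: the butenolide is bought intact and joined at C16 by a Heck reaction; then ring A and ring B close in the same flask.

## Assumptions
- Stereochemistry: read literally, the SMILES has H-5 and the C10 methyl on the same face. This is a cis-decalin, (4aR,8aS), that is 5R,10S, and that is the compound made here.
- Atom labels follow labdane numbering: C4 is the CMe2 carbon, C5 and C10 are the ring-fusion carbons, C8=C9 is the ring olefin, C11/C12 are the tether CH2 groups, C13 bears the CH2OH carbon (C24), and C14–C16 lead to the butenolide.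
- Supply: nerylacetone is bought as the pure Z isomer. It can also be distilled out of cheap technical geranylacetone.
- Catalyst sense: the IDPi enantiomer used is the one whose imposed ring A chair helicity, applied to the Z olefin, gives 10S,5R. Both catalyst enantiomers are equally available.

## Route

Step 1
Reactants: 1 nerylacetone, (5Z)-6,10-dimethylundeca-5,9-dien-2-one; 2 (4-carboxybutyl)triphenylphosphonium bromide
Product: 5 methyl (9Z)-6,10,14-trimethylpentadeca-5,9,13-trienoate as a 5E/5Z mixture, via ylide carboxylate 3 (not isolated), via potassium trienoate 4 (not isolated)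
Conditions: 2 (1.5 equiv), KOtBu (3.0 equiv), THF, 0 °C; 1, 0 °C to rt, 12 h; then MeI, DMF, rt
Reagents that add atoms: iodomethane, CI
Why: Wittig olefination of a methyl ketone by the non-stabilised ylide 3, followed by SN2 O-methylation of carboxylate 4; the new C8=C9 olefin forms as roughly a 1:1 E/Z mixture, which is harmless because C9 becomes sp2 again in step 5, and the Z olefin of 1 is untouched.

Step 2
Reactants: 5 methyl (9Z)-6,10,14-trimethylpentadeca-5,9,13-trienoate
Product: 7 (9Z)-6,10,14-trimethylpentadeca-5,9,13-trienal as a 5E/5Z mixture, via aluminium hemiacetal 6 (not isolated)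
Conditions: DIBAL-H (1.1 equiv), CH2Cl2, −78 °C; MeOH, then aq. Rochelle salt
Reagents that add atoms: none
Why: Partial ester reduction with DIBAL-H, in which the tetrahedral aluminium hemiacetal 6 is stable at −78 °C and collapses to the aldehyde only on work-up; the isolated trisubstituted olefins are inert and no stereocentre is formed.

Step 3
Reactants: 8 4-bromofuran-2(5H)-one; 9 acrolein
Product: 10 (2E)-3-(5-oxo-2,5-dihydrofuran-3-yl)prop-2-enal
Conditions: Pd(OAc)2 (5 mol %), n-Bu4NCl, NaHCO3, DMF, 50 °C
Reagents that add atoms: none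
Why: Mizoroki–Heck reaction under Jeffery conditions, in which zerovalent palladium formed in situ inserts into the activated C–Br bond of 8, adds to the unsubstituted terminus of acrolein and gives the E-enal by syn β-hydride elimination; NaHCO3 is too weak to open or deprotonate the butenolide.

Step 4
Reactants: 7 (9Z)-6,10,14-trimethylpentadeca-5,9,13-trienal; 10 (2E)-3-(5-oxo-2,5-dihydrofuran-3-yl)prop-2-enal
Product: 12 (2E,4E)-5-(5-oxo-2,5-dihydrofuran-3-yl)-2-[(7Z)-4,8,12-trimethyltrideca-3,7,11-trien-1-yl]penta-2,4-dienal as a 3E/3Z mixture in the side chain, via aldol adduct 11 (not isolated)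
Conditions: 10 (1.5 equiv), pyrrolidine (20 mol %), PhCO2H (20 mol %), 4 Å MS, CH2Cl2, rt, 7 added over 6 h
Reagents that add atoms: none
Why: Amine-catalysed crossed aldol condensation (enamine donor, addition, then E1cB loss of water), in which 10 has no α-hydrogen and can only be the acceptor, slow addition keeps 7 from self-condensing, and reversible iminium/dienamine formation equilibrates the new C13=C14 bond to the favoured E-2-alkylenal geometry (CHO trans to the vinyl group, avoiding A1,3 strain), which is the geometry of the target.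

Step 5
Reactants: 12 (2E,4E)-5-(5-oxo-2,5-dihydrofuran-3-yl)-2-[(7Z)-4,8,12-trimethyltrideca-3,7,11-trien-1-yl]penta-2,4-dienal
Product: 15 (2E,4E)-5-(5-oxo-2,5-dihydrofuran-3-yl)-2-{2-[(4aR,8aS)-2,5,5,8a-tetramethyl-3,4,4a,5,6,7,8,8a-octahydronaphthalen-1-yl]ethyl}penta-2,4-dienal, via ring B 7-ene isomer 13 (not isolated), via exocyclic 8(17)-ene isomer 14 (not isolated)
Conditions: IDPi acid HN[P(=NSO2CF3)(O2C20H10Ar2)]2 (BINOL-derived, Ar = spiro[cyclohexane-1,9'-fluoren]-2'-yl, 5 mol % of the antipode that gives 15), (CF3)3COH, −10 °C, 72 h; then 25 °C, 12 h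
Reagents that add atoms: none
Why: Proposed new method: the confined chiral acid protonates the most accessible and most electron-rich olefin (terminal C3=C4), ring A and then ring B close by anti addition across the (Z)-C5=C10 olefin (Stork–Eschenmoser stereospecificity, so H-5 and the C10 methyl end up cis, and the pocket-imposed ring A chair helicity fixes 10S and hence 5R), the cascade halts at the C8 cation because attack by C13=C14 would place a cation next to the formyl group of a tail further deactivated by solvent hydrogen bonding, and proton loss followed by re-protonation of 13 and 14 by the same acid funnels all material, from both C8=C9 geometries of 12, into the tetrasubstituted 8(9)-olefin as the thermodynamic sink without touching C5 or C10; the closest known reaction types are the IDPi-catalysed, hydroxyl-terminated asymmetric polyene cyclisation of homofarnesol in perfluorinated alcohols and the cyclisation of polyprenoids by chiral Lewis-acid-assisted Brønsted acids.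

Step 6
Reactants: 15 the bicyclic dienal from step 5
Product: 16 4-{(1E,3E)-4-(hydroxymethyl)-6-[(4aR,8aS)-2,5,5,8a-tetramethyl-3,4,4a,5,6,7,8,8a-octahydronaphthalen-1-yl]hexa-1,3-dien-1-yl}furan-2(5H)-one (target)
Conditions: NaBH4, CeCl3·7H2O, MeOH/THF, −78 to −40 °C
Reagents that add atoms: none
Why: Luche reduction, in which the hard alkoxyborohydride attacks the aldehyde 1,2 within minutes at low temperature while the lactone carbonyl and the conjugated triene are left alone, so no stereocentre or olefin geometry changes.

## Compound list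
1 | nerylacetone, (5Z)-6,10-dimethylundeca-5,9-dien-2-one | CC(=O)CC/C=C(/C)CCC=C(C)C | starting material
2 | (4-carboxybutyl)triphenylphosphonium bromide | [Br-].OC(=O)CCCC[P+](c1ccccc1)(c1ccccc1)c1ccccc1 | starting material
3 | potassium 5-(triphenyl-λ5-phosphanylidene)pentanoate (ylide carboxylate) | [K+].[O-]C(=O)CCCC=P(c1ccccc1)(c1ccccc1)c1ccccc1 | intermediate
4 | potassium (9Z)-6,10,14-trimethylpentadeca-5,9,13-trienoate (5E/5Z) | [K+].[O-]C(=O)CCCC=C(C)CC/C=C(/C)CCC=C(C)C | intermediate
5 | methyl (9Z)-6,10,14-trimethylpentadeca-5,9,13-trienoate (5E/5Z) | COC(=O)CCCC=C(C)CC/C=C(/C)CCC=C(C)C | intermediate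
6 | diisobutylaluminium hemiacetal of 5 | COC(CCCC=C(C)CC/C=C(/C)CCC=C(C)C)O[Al](CC(C)C)CC(C)C | intermediate
7 | (9Z)-6,10,14-trimethylpentadeca-5,9,13-trienal (5E/5Z) | O=CCCCC=C(C)CC/C=C(/C)CCC=C(C)C | intermediate
8 | 4-bromofuran-2(5H)-one | O=C1C=C(Br)CO1 | starting material
9 | acrolein | C=CC=O | starting material
10 | (2E)-3-(5-oxo-2,5-dihydrofuran-3-yl)prop-2-enal | O=C/C=C/C1=CC(=O)OC1 | intermediate
11 | aldol adduct of 7 and 10 (β-hydroxy aldehyde, diastereomer mixture) | O=CC(CCC=C(C)CC/C=C(/C)CCC=C(C)C)C(O)/C=C/C1=CC(=O)OC1 | intermediate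
12 | acyclic (2E,4E)-dienal with (7Z)-homofarnesyl chain (C8=C9 E/Z) | CC(C)=CCC/C(C)=C\CCC(C)=CCC/C(=C\C=C\C1=CC(=O)OC1)C=O | intermediate
13 | cis-fused bicyclic dienal, 7-ene isomer (C9 epimers) | CC=1C(CC/C(=C\C=C\C3=CC(=O)OC3)C=O)[C@@]2(C)CCCC(C)(C)[C@H]2CC=1 | intermediate
14 | cis-fused bicyclic dienal, exocyclic 8(17)-ene isomer (C9 epimers) | C=C1C(CC/C(=C\C=C\C3=CC(=O)OC3)C=O)[C@@]2(C)CCCC(C)(C)[C@H]2CC1 | intermediate
15 | (4aR,8aS) bicyclic (2E,4E)-dienal, 8(9)-ene | CC1=C(CC/C(=C\C=C\C2=CC(=O)OC2)C=O)[C@@]2(C)CCCC(C)(C)[C@H]2CC1 | intermediate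
16 | target, CNP0232848.3 | CC1=C(CC/C(=C\C=C\C2=CC(=O)OC2)CO)[C@@]2(C)CCCC(C)(C)[C@H]2CC1 | target

## Step count and risks
Total steps: 6. Longest linear sequence: 5 (steps 1, 2, 4, 5, 6).

**Step 5 (highest risk).**
- A stepwise C10 cation could leak to the trans fusion or stop at monocyclic products.
- The two C8=C9 isomers of 12 may cyclise with different selectivity.
- The olefin equilibration may be slow in the catalyst pocket.
- The activated dienal may react with the new ring olefin.

The fallback sets out from 5 and comes back at 15. The rings are closed before the sensitive tail exists. Ester 5 is cyclised with the stoichiometric chiral Lewis-acid-assisted Brønsted acid made from (R)-2'-[(2-fluorobenzyl)oxy]-1,1'-binaphthalen-2-ol and SnCl4 (toluene, −78 °C). The crude product is equilibrated with catalytic I2 in toluene at 80 °C, which a simple ester tolerates, to give methyl 4-[(4aR,8aS)-2,5,5,8a-tetramethyl-3,4,4a,5,6,7,8,8a-octahydronaphthalen-1-yl]butanoate F1. DIBAL-H at −78 °C then gives 4-[(4aR,8aS)-2,5,5,8a-tetramethyl-3,4,4a,5,6,7,8,8a-octahydronaphthalen-1-yl]butanal F2. Condensation of F2 with 10 as in step 4 delivers 15.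

**Step 4.**
- The enamine may add to 10 in Michael fashion.
- Aldehyde 7 may self-condense.
- The amine may damage the butenolide.

The fallback sets out from 7 (with 10) and comes back at 12. It replaces amine catalysis by a stepwise Lewis-acid sequence. Aldehyde 7 with TMSOTf/Et3N gives the trimethylsilyl enol ether of 7 F3. A Mukaiyama aldol addition of F3 to 10 (BF3·OEt2, CH2Cl2, −78 °C) gives 11 as an isolated compound. MsCl/Et3N converts 11 into the mesylate of 11 F4, which loses methanesulfonic acid on addition of DBU to give 12. The E geometry is again the thermodynamic one.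

**Step 3.**
- Acrolein may polymerise.
- Bromide 8 is labile under Heck conditions.

The fallback sets out from 8 and comes back at 10. Stille coupling of 8 with (E)-3-(tributylstannyl)prop-2-en-1-ol (Pd(PPh3)4, CuI, DMF, rt) gives 4-[(1E)-3-hydroxyprop-1-en-1-yl]furan-2(5H)-one F5. MnO2 in CH2Cl2 oxidises F5 to 10.

## Further compounds
F1 | step 5 | methyl 4-[(4aR,8aS)-2,5,5,8a-tetramethyl-3,4,4a,5,6,7,8,8a-octahydronaphthalen-1-yl]butanoate | CC1=C(CCCC(=O)OC)[C@@]2(C)CCCC(C)(C)[C@H]2CC1
F2 | step 5 | 4-[(4aR,8aS)-2,5,5,8a-tetramethyl-3,4,4a,5,6,7,8,8a-octahydronaphthalen-1-yl]butanal | CC1=C(CCCC=O)[C@@]2(C)CCCC(C)(C)[C@H]2CC1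
F3 | step 4 | trimethylsilyl enol ether of 7 | C[Si](C)(C)OC=CCCC=C(C)CC/C=C(/C)CCC=C(C)C
F4 | step 4 | mesylate of 11 | O=CC(CCC=C(C)CC/C=C(/C)CCC=C(C)C)C(OS(C)(=O)=O)/C=C/C1=CC(=O)OC1
F5 | step 3 | 4-[(1E)-3-hydroxyprop-1-en-1-yl]furan-2(5H)-one | OC/C=C/C1=CC(=O)OC1
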